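**Plan**

- Retrosynthesis: the target is first re-closed between the phenol oxygen ortho to the chain and the ketone carbon C3 to give a 2-siloxychroman ketal. That dihydropyran ring is then cut at C1–C2 and at O–C3 (retro hetero-Diels-Alder) into an ortho-quinone methide and the 2-siloxy-1-alkene of a methyl ketone.
- Enabling feature: the ortho OH oxygen, the two aromatic carbons between it and the chain, C1, C2 and the ketone carbon C3 are the six atoms of a dihydropyran ring, so the target is a ring-opened 2-oxychroman. Taking away the benzylic C1 leaves mirror-symmetric 2-methoxyresorcinol, whose ring carbons C4 and C6 are equivalent.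
- Further cuts: aryl–C1 and C1–N of a Mannich base (C1 comes from formaldehyde), O–Si of the enol ether, and the aryl–C7 bond of the anisyl chain, back to 4-iodoanisole and hex-5-yn-2-one.
- Forward order: Sonogashira coupling, alkyne hydrogenation and kinetic O-silylation build the chain, and aminomethylation gives the arene partner. The halves are joined as the only new ring (the dihydropyran of a chroman) closes in the cycloaddition, and fluoride then opens that ring to the acyclic hydroxy ketone.
- Stereochemistry: the target has no stereocenter and no stereogenic alkene. The ketal carbon of the cycloadduct forms racemic and disappears on ring opening.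

Key step: step 5

Assumption: the 2-hydroxychroman hemiketal released in the last step is taken to open spontaneously, since hemiketals between a phenol and a dialkyl ketone lie on the side of the open hydroxy ketone; LDA is used as the commercial solution.

**Route**

Step 1
Reactants: 1 4-iodoanisole; 2 hex-5-yn-2-one
Product: 3 6-(4-methoxyphenyl)hex-5-yn-2-one
Conditions: PdCl2(PPh3)2 (2 mol%), CuI (4 mol%), Et3N, THF, rt, degassed
Reagents that add atoms: none
Why: Sonogashira coupling of an aryl iodide with a terminal alkyne runs at room temperature even on the electron-rich anisole ring, the ketone is a spectator, and exclusion of oxygen suppresses oxidative alkyne dimerization.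

Step 2
Reactants: 3 6-(4-methoxyphenyl)hex-5-yn-2-one
Product: 4 6-(4-methoxyphenyl)hexan-2-one
Conditions: H2 (1 atm), 10% Pd/C, EtOAc, rt
Reagents that add atoms: none
Why: heterogeneous catalytic hydrogenation takes the alkyne to the alkane, while the dialkyl ketone and the aryl methyl ether are inert at atmospheric pressure.

Step 3
Reactants: 4 6-(4-methoxyphenyl)hexan-2-one
Product: 6 tert-butyl{[6-(4-methoxyphenyl)hex-1-en-2-yl]oxy}dimethylsilane, via terminal lithium enolate 5 (not isolated)
Conditions: LDA (1.1 equiv, commercial solution), THF, −78 °C, 4 added dropwise; then TBSCl (1.2 equiv), DMPU, −78 °C to 0 °C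
Reagents that add atoms: tert-butyldimethylsilyl chloride (TBSCl), CC(C)(C)[Si](C)(C)Cl
Why: kinetic enolization with a hindered lithium amide removes a proton from the less hindered methyl group (the ketone is added to excess base so the enolate cannot equilibrate), and the silyl chloride traps the enolate on oxygen to give the 2-siloxy-1-alkene.

Step 4
Reactants: 7 2-methoxyresorcinol; 8 formaldehyde (as paraformaldehyde)
Product: 10 4-[(dimethylamino)methyl]-2-methoxybenzene-1,3-diol, via (dimethylamino)methanol 9 (not isolated)
Conditions: (CH2O)n (1.0 equiv) and 40% aq Me2NH (1.0 equiv) premixed in EtOH, added slowly to 7 (1.3 equiv), EtOH, 0 °C to rt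
Reagents that add atoms: dimethylamine, CNC
Why: in this phenolic Mannich reaction the iminium ion from the hemiaminal attacks the ring carbon that is ortho to one OH and para to the other; the two such carbons are equivalent by symmetry, so one regioisomer results, and limiting formaldehyde with excess 7 holds the reaction at mono-substitution.

Step 5
Reactants: 10 4-[(dimethylamino)methyl]-2-methoxybenzene-1,3-diol; 6 tert-butyl{[6-(4-methoxyphenyl)hex-1-en-2-yl]oxy}dimethylsilane
Product: 12 rac-2-{[tert-butyl(dimethyl)silyl]oxy}-8-methoxy-2-[4-(4-methoxyphenyl)butyl]chroman-7-ol, via ortho-quinone methide 11 (not isolated)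
Conditions: 6 (3 equiv), o-xylene, 140 °C, 10 added slowly as a 1,4-dioxane solution, N2 sweep to carry off Me2NH
Reagents that add atoms: none
Why: On heating, the proton of the hydrogen-bonded ortho OH of 10 moves to nitrogen and dimethylamine is expelled, which gives ortho-quinone methide 11, an electron-poor 1-oxabutadiene with an electrophilic exocyclic CH2. The electron-rich 1,1-disubstituted silyl enol ether 6 adds to it in an inverse-electron-demand hetero-Diels-Alder reaction, its terminal CH2 bonding to the methylene carbon of 11 (C1–C2 of the heptanone chain) and its siloxy-bearing carbon to the carbonyl oxygen, and rearomatization makes the addition irreversible. The closest known reaction type is the thermal trapping of ortho-quinone methides released from phenolic Mannich bases by enol ethers, enamines and silyl enol ethers to give 2-oxychromans. The dihydropyran ring of the chroman is closed by this intermolecular [4+2] cycloaddition; a stepwise variant (Michael addition, then 6-exo-trig attack of the phenol oxygen on the silyloxocarbenium ion) or entry through the para-quinone methide formed via the other OH would close the same ring. The only new stereocenter, the ketal carbon C2 of the chroman, is under no control and forms as a racemate, which is of no consequence because step 6 turns it into the carbonyl carbon. The step needs 11 to be captured by 6 and not by a further resorcinol ring, and it needs one orientation of addition: the first is secured by adding 10 slowly to an excess of 6 so that 11 stays dilute, the second by the matched polarization of the oxadiene (electrophilic CH2) and of the enol ether (nucleophilic CH2).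

Step 6
Reactants: 12 rac-2-{[tert-butyl(dimethyl)silyl]oxy}-8-methoxy-2-[4-(4-methoxyphenyl)butyl]chroman-7-ol
Product: 14 1-(2,4-dihydroxy-3-methoxyphenyl)-7-(4-methoxyphenyl)heptan-3-one (target CNP0165192.0), via 2-hydroxychroman hemiketal 13 (not isolated)
Conditions: HF·pyridine, pyridine, THF, 0 °C to rt; aq NaHCO3 work-up
Reagents that add atoms: none
Why: fluoride-driven Si–O cleavage of the silyl ketal releases the hemiketal, which collapses by ring-chain tautomerism to the phenol and the ketone; the aryl methyl ethers and free phenols are untouched, and any aryl silyl ether formed by silyl transfer in step 5 would be cleaved as well.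

**Compound list**

1 | 4-iodoanisole (1-iodo-4-methoxybenzene) | COc1ccc(I)cc1 | starting material
2 | hex-5-yn-2-one | CC(=O)CCC#C | starting material
3 | 6-(4-methoxyphenyl)hex-5-yn-2-one | COc1ccc(C#CCCC(C)=O)cc1 | intermediate
4 | 6-(4-methoxyphenyl)hexan-2-one | COc1ccc(CCCCC(C)=O)cc1 | intermediate
5 | lithium 6-(4-methoxyphenyl)hex-1-en-2-olate (terminal lithium enolate, not isolated) | [Li+].[O-]C(=C)CCCCc1ccc(OC)cc1 | intermediate
6 | tert-butyl{[6-(4-methoxyphenyl)hex-1-en-2-yl]oxy}dimethylsilane | COc1ccc(CCCCC(=C)O[Si](C)(C)C(C)(C)C)cc1 | intermediate
7 | 2-methoxyresorcinol (2-methoxybenzene-1,3-diol) | COc1c(O)cccc1O | starting material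
8 | formaldehyde (used as paraformaldehyde) | C=O | starting material
9 | (dimethylamino)methanol (hemiaminal, not isolated) | CN(C)CO | intermediate
10 | 4-[(dimethylamino)methyl]-2-methoxybenzene-1,3-diol | CN(C)Cc1ccc(O)c(OC)c1O | intermediate
11 | 3-hydroxy-2-methoxy-6-methylidenecyclohexa-2,4-dien-1-one (ortho-quinone methide, not isolated) | C=C1C=CC(O)=C(OC)C1=O | intermediate
12 | rac-2-{[tert-butyl(dimethyl)silyl]oxy}-8-methoxy-2-[4-(4-methoxyphenyl)butyl]chroman-7-ol | COc1ccc(CCCCC2(O[Si](C)(C)C(C)(C)C)CCc3ccc(O)c(OC)c3O2)cc1 | intermediate
13 | rac-8-methoxy-2-[4-(4-methoxyphenyl)butyl]chromane-2,7-diol (hemiketal, not isolated) | COc1ccc(CCCCC2(O)CCc3ccc(O)c(OC)c3O2)cc1 | intermediate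
14 | 1-(2,4-dihydroxy-3-methoxyphenyl)-7-(4-methoxyphenyl)heptan-3-one (CNP0165192.0) | COc1ccc(CCCCC(=O)CCc2ccc(O)c(OC)c2O)cc1 | target

**Step count**

Total: 6 steps. Longest linear sequence: 5 steps (steps 1, 2, 3, 5, 6 from 4-iodoanisole); the arene branch joins after one step (step 4).

**Steps most likely to fail**

1. Step 5. The quinone methide may be consumed by attack of further resorcinol rings (oligomerization through methylene bridges), and the enol silane may be protodesilylated by the phenolic OH groups at 140 °C before it can add. The fallback gives up the cycloaddition and makes C1–C2 as an alkene by condensation; it sets out from 7 and 4 and comes back to the route at 14. Compound 7 is benzylated twice (BnBr, K2CO3, DMF) to 1,3-bis(benzyloxy)-2-methoxybenzene F1. Vilsmeier-Haack formylation (POCl3, DMF) para to one benzyloxy group gives 2,4-bis(benzyloxy)-3-methoxybenzaldehyde F2. Claisen-Schmidt condensation of F2 with methyl ketone 4 (NaOH, EtOH, rt), which under basic conditions takes place at the methyl group, gives (E)-1-[2,4-bis(benzyloxy)-3-methoxyphenyl]-7-(4-methoxyphenyl)hept-1-en-3-one F3. Hydrogenation (H2, Pd/C, EtOAc/EtOH) saturates the alkene and removes both benzyl groups to give 14.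

2. Step 4. Aminomethylation may run on to the second equivalent ring position, and the Mannich base may alkylate a second resorcinol ring to a diarylmethane. The fallback replaces the Mannich reaction by a formylation that limits itself to one substitution; it sets out from 7 and comes back at 10. Vilsmeier-Haack formylation of the free resorcinol (POCl3, DMF, MeCN, then aqueous hydrolysis) stops after one substitution because the iminium and formyl groups deactivate the ring, and gives 2,4-dihydroxy-3-methoxybenzaldehyde F4. Reductive amination of F4 with Me2NH and NaBH(OAc)3 in THF gives 10.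

3. Step 3. Enolization may leak to the internal CH2, the enolate may equilibrate during the slow silylation, and the enol silane may hydrolyse on isolation. The fallback fixes the reactive carbon with an ester group in place of kinetic deprotonation; it sets out from 4 and comes back at 14. Carbethoxylation of 4 with NaH and diethyl carbonate in THF at reflux, which acylates the methyl side under thermodynamic control, gives ethyl 7-(4-methoxyphenyl)-3-oxoheptanoate F5. This proton-tolerant β-keto ester is alkylated by Mannich base 10 in refluxing toluene (conjugate addition to the quinone methide) to give racemic ethyl 2-[(2,4-dihydroxy-3-methoxyphenyl)methyl]-7-(4-methoxyphenyl)-3-oxoheptanoate F6, which may sit as its cyclic hemiketal. Dealkoxycarbonylation (NaCl, wet DMSO, 150 °C) then gives 14.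

**Further compounds**

F1 | step 5 | 1,3-bis(benzyloxy)-2-methoxybenzene | COc1c(OCc2ccccc2)cccc1OCc1ccccc1
F2 | step 5 | 2,4-bis(benzyloxy)-3-methoxybenzaldehyde | COc1c(OCc2ccccc2)ccc(C=O)c1OCc1ccccc1
F3 | step 5 | (E)-1-[2,4-bis(benzyloxy)-3-methoxyphenyl]-7-(4-methoxyphenyl)hept-1-en-3-one | COc1ccc(CCCCC(=O)/C=C/c2ccc(OCc3ccccc3)c(OC)c2OCc2ccccc2)cc1
F4 | step 4 | 2,4-dihydroxy-3-methoxybenzaldehyde | COc1c(O)ccc(C=O)c1O
F5 | step 3 | ethyl 7-(4-methoxyphenyl)-3-oxoheptanoate | CCOC(=O)CC(=O)CCCCc1ccc(OC)cc1
F6 | step 3 | rac-ethyl 2-[(2,4-dihydroxy-3-methoxyphenyl)methyl]-7-(4-methoxyphenyl)-3-oxoheptanoate | CCOC(=O)C(Cc1ccc(O)c(OC)c1O)C(=O)CCCCc1ccc(OC)cc1
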